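**Retrosynthetic overview** (longipinane numbering: chain C1–C11 with extra bonds C1–C11, C4–C10 and C5–C11; C1 ketone, C2=C3, C7 angelate, C9 acetate)
1. Target ⇒ allylic oxidation at C1, C2=C3 from a C3 tertiary alcohol, and both esters from a C7,C9-dione (CBS reduction at C9, then Evans–Tishchenko reduction).
2. Dione ⇒ monocyclic cyclohexene oxide 14 by breaking C4–C10 (cyclobutane) and C8–C9 (seven-membered ring) together: a nitrile-anion epoxide opening relayed into an enolate–nitrile ring closure.
3. Enabling feature: C9 sits directly on quaternary C10, so C9 can be a nitrile carbon and C10 its carbanion; C4 is the secondary end of a C3–C4 epoxide whose tertiary end carries the C3 methyl; the C7 ketone, flanked by quaternary C6, can enolise only at C8.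
4. Ring order: six-membered ring (C1–C5, C11) by Diels–Alder reaction, then cyclobutane and seven-membered ring in the key step.

Key step: step 9

Remark: the (S)-configured oxazaborolidinium catalyst in step 3 is assumed to give the (1S,6R) adduct 7; if the sense were opposite, its enantiomer would be used with no other change.

Step 1
Reactants: 1 3-bromo-3-methylbutan-2-one; 2 3-methylbut-2-enal
Product: 4 methyl 3,3,6-trimethyl-2-oxohept-5-en-4-yl carbonate (racemic), via zinc aldolate 3 (not isolated)
Conditions: Zn dust (Me3SiCl-activated), THF, 0 → 25 °C; then ClCO2Me, 0 °C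
Reagents that add atoms: methyl chloroformate, COC(=O)Cl
Why: Reformatsky reaction, in which the zinc enolate forms only at the bromine-bearing tertiary carbon and adds 1,2 to the enal, the zinc alkoxide being acylated in the same flask; the racemic carbinol centre is removed in step 2.

Step 2
Reactants: 4 methyl 3,3,6-trimethyl-2-oxohept-5-en-4-yl carbonate
Product: 5 (4E)-3,3,6-trimethylhepta-4,6-dien-2-one
Conditions: Pd(PPh3)4 (5 mol %), THF, 65 °C
Reagents that add atoms: none
Why: Tsuji-type elimination, in which zerovalent palladium ionises the allylic carbonate to a π-allyl complex whose only β-hydrogens are on the methyl groups, so β-hydride elimination should give the conjugated E-diene with loss of CO2 and methanol.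

Step 3
Reactants: 5 (4E)-3,3,6-trimethylhepta-4,6-dien-2-one; 6 but-3-en-2-one
Product: 7 3-[(1S,6R)-6-acetyl-3-methylcyclohex-2-en-1-yl]-3-methylbutan-2-one
Conditions: (S)-o-tolyl-oxazaborolidinium triflimide (20 mol %), CH2Cl2, −78 → −40 °C
Reagents that add atoms: none
Why: Lewis-acid-catalysed Diels–Alder reaction, in which the 1-alkyl and 3-methyl groups of the diene both direct the acetyl-bearing carbon next to the substituted diene terminus, the endo transition state places acetyl and side chain cis, and the chiral cation shields one enone face so that the (1S,6R) adduct should predominate.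

Step 4
Reactants: 7 3-[(1S,6R)-6-acetyl-3-methylcyclohex-2-en-1-yl]-3-methylbutan-2-one
Product: 8 3-methyl-3-[(1S,6R)-3-methyl-6-(prop-1-en-2-yl)cyclohex-2-en-1-yl]butan-2-one
Conditions: Ph3PCH3Br, KN(SiMe3)2, THF, −78 → 0 °C
Reagents that add atoms: methyltriphenylphosphonium bromide, C[P+](c1ccccc1)(c1ccccc1)c1ccccc1.[Br-]
Why: Wittig methylenation, in which the ring acetyl group reacts while the methyl ketone on the quaternary carbon is too hindered at 0 °C, and the salt-free ylide at low temperature should leave the adjacent stereocentre untouched.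

Step 5
Reactants: 8 3-methyl-3-[(1S,6R)-3-methyl-6-(prop-1-en-2-yl)cyclohex-2-en-1-yl]butan-2-one
Product: 10 3-[(1R,6R)-6-(1-hydroxypropan-2-yl)-3-methylcyclohex-2-en-1-yl]-3-methylbutan-2-one (both side-chain epimers), via trialkylborane 9 (not isolated)
Conditions: 9-BBN, THF, 0 → 25 °C; then H2O2, NaOH, H2O, 0 °C
Reagents that add atoms: hydrogen peroxide, OO
Why: Hydroboration–oxidation, in which 9-BBN adds anti-Markovnikov to the 1,1-disubstituted alkene much faster than to the trisubstituted ring alkene or the hindered ketone; the new side-chain stereocentre is erased in step 9.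

Step 6
Reactants: 10 3-[(1R,6R)-6-(1-hydroxypropan-2-yl)-3-methylcyclohex-2-en-1-yl]-3-methylbutan-2-one
Product: 12 2-[(1R,2R)-4-methyl-2-(2-methyl-3-oxobutan-2-yl)cyclohex-3-en-1-yl]propanenitrile (both epimers at C2 of the nitrile), via aldehyde 11 (not isolated)
Conditions: TEMPO (10 mol %), PhI(OAc)2, NH4OAc, MeCN–H2O, 25 °C
Reagents that add atoms: ammonium acetate, [NH4+].CC(=O)[O-]
Why: Oxidative conversion of a primary alcohol into a nitrile (oxoammonium oxidation to the aldehyde, condensation with ammonia, second oxidation of the aldimine), which should leave alkene and ketone untouched.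

Step 7
Reactants: 12 2-[(1R,2R)-4-methyl-2-(2-methyl-3-oxobutan-2-yl)cyclohex-3-en-1-yl]propanenitrile
Product: 13 2-[(1R,4S,5S,6S)-1-methyl-5-(2-methyl-3-oxobutan-2-yl)-7-oxabicyclo[4.1.0]heptan-4-yl]propanenitrile
Conditions: mCPBA, NaHCO3, CH2Cl2, 0 °C
Reagents that add atoms: 3-chloroperbenzoic acid, OOC(=O)c1cccc(Cl)c1
Why: Prilezhaev epoxidation of the only alkene from the face opposite the two cis side chains, which sets the epoxide trans to both, as needed for backside attack in step 9.

Step 8
Reactants: 13 2-[(1R,4S,5S,6S)-1-methyl-5-(2-methyl-3-oxobutan-2-yl)-7-oxabicyclo[4.1.0]heptan-4-yl]propanenitrile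
Product: 14 2-[(1R,4S,5S,6S)-1-methyl-5-{2-methyl-3-[(trimethylsilyl)oxy]but-3-en-2-yl}-7-oxabicyclo[4.1.0]heptan-4-yl]propanenitrile
Conditions: Me3SiCl, LiN(i-Pr)2, THF, −78 °C (in situ quench)
Reagents that add atoms: chlorotrimethylsilane, C[Si](C)(C)Cl
Why: Kinetic enolisation and O-silylation; the ketone, enolisable only at its methyl group, is far more acidic than the nitrile α-position, so only the silyl enol ether should form.

Step 9
Reactants: 14 2-[(1R,4S,5S,6S)-1-methyl-5-{2-methyl-3-[(trimethylsilyl)oxy]but-3-en-2-yl}-7-oxabicyclo[4.1.0]heptan-4-yl]propanenitrile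
Product: 18 (3R,4S,5R,10S,11R)-3-hydroxylongipinane-7,9-dione, via potassium alkoxide 15 (not isolated), via potassium enolate 16 (not isolated), via vinylogous amide 17 (not isolated)
Conditions: KN(SiMe3)2 (1.2 equiv), THF, −78 → −20 °C, then 25 → 50 °C; then AcOH–H2O–THF, 25 °C
Reagents that add atoms: water, O
Why: KN(SiMe3)2 removes the nitrile α-hydrogen and the planar C10 carbanion opens the C3–C4 epoxide at the secondary carbon C4 by backside attack (closest known type: nitrile-anion epoxide cyclisation to cyclobutanes), closing the cyclobutane C4–C5–C11–C10 in a 4-exo-tet mode, attack at tertiary C3 being blocked. The tertiary potassium alkoxide released at C3 then takes the trimethylsilyl group from the C7 enol ether on warming (alkoxide cleavage of a silyl enol ether), and the unmasked potassium enolate adds through C8 to the C9 nitrile in a 7-exo-dig Thorpe-type closure of the seven-membered ring, giving a vinylogous amide that aqueous acetic acid hydrolyses to the 7,9-dione. C4 is set by inversion at the epoxide carbon (the epoxide lies trans to the side chains from step 7), and C10 by the bridging geometry together with the preference of the slim cyano group, not the methyl group, for the crowded position beside the C6 quaternary carbon; only that epimer can reach the enolate, so the second closure also filters the configuration. The selectivity that matters is between the two carbon nucleophiles: a free C8 enolate would open the epoxide in a 5-exo mode, and this is prevented because the enolate stays masked as the silyl ether until an alkoxide, which exists only after the cyclobutane has formed, releases it, and because the cyclisation is run cold before the relay is allowed by warming. The C7 ketone can enolise only towards C8 since C6 is quaternary, so the second closure has no regiochemical alternative.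

Step 10
Reactants: 18 (3R,4S,5R,10S,11R)-3-hydroxylongipinane-7,9-dione
Product: 19 (3R,4S,5R,9R,10S,11R)-3,9-dihydroxylongipinan-7-one
Conditions: (S)-Me-CBS oxazaborolidine (0.3 equiv), catecholborane (2.2 equiv), toluene, −78 °C; then MeOH, aq. NaHCO3
Reagents that add atoms: none
Why: Corey–Bakshi–Shibata reduction, in which the catalyst distinguishes quaternary C10 (large) from the C8 methylene (small) at the C9 carbonyl, so the (S)-catalyst should give the 9R carbinol by reagent control; the C7 carbonyl, flanked on both faces by the C6 methyl groups, should react more slowly.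

Step 11
Reactants: 19 (3R,4S,5R,9R,10S,11R)-3,9-dihydroxylongipinan-7-one
Product: 20 (3R,4S,5R,7R,9R,10S,11R)-3,7-dihydroxylongipinan-9-yl acetate
Conditions: SmI2 (0.3 equiv), CH3CHO (8 equiv), THF, −10 °C
Reagents that add atoms: acetaldehyde, CC=O
Why: Evans–Tishchenko reduction, in which the samarium-bound hemiacetal formed from the C9 hydroxyl and acetaldehyde delivers hydride intramolecularly to the C7 carbonyl, giving the 7,9-anti diol (7R) with the acetate already on O9.

Step 12
Reactants: 20 (3R,4S,5R,7R,9R,10S,11R)-3,7-dihydroxylongipinan-9-yl acetate; 21 angelic acid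
Product: 23 (3R,4S,5R,7R,9R,10S,11R)-9-acetoxy-3-hydroxylongipinan-7-yl (2Z)-2-methylbut-2-enoate, via mixed anhydride 22 (not isolated)
Conditions: 2,4,6-Cl3C6H2COCl, Et3N, toluene, 25 °C; then 20, 80 °C
Reagents that add atoms: none
Why: Yamaguchi-type mixed-anhydride esterification run without a nucleophilic catalyst, which should acylate the secondary C7 hydroxyl with retention of the Z geometry while the tertiary C3 hydroxyl stays free.

Step 13
Reactants: 23 (3R,4S,5R,7R,9R,10S,11R)-9-acetoxy-3-hydroxylongipinan-7-yl (2Z)-2-methylbut-2-enoate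
Product: 24 (4R,5R,7R,9R,10S,11R)-9-acetoxylongipin-2-en-7-yl (2Z)-2-methylbut-2-enoate
Conditions: Burgess reagent (MeO2CNSO2NEt3 inner salt), toluene, 50 °C
Reagents that add atoms: none
Why: Burgess dehydration by syn-elimination; one C2 hydrogen is held syn-coplanar to the C3–O bond in the flattened three-carbon bridge and bridgehead C4 cannot become sp2, so the endocyclic trisubstituted C2=C3 alkene should form.

Step 14
Reactants: 24 (4R,5R,7R,9R,10S,11R)-9-acetoxylongipin-2-en-7-yl (2Z)-2-methylbut-2-enoate
Product: 25 (4R,5S,7R,9R,10R,11R)-9-acetoxy-1-oxolongipin-2-en-7-yl (2Z)-2-methylbut-2-enoate (CNP0260482.1)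
Conditions: Rh2(cap)4 [dirhodium tetrakis(caprolactamate)] (1 mol %), t-BuOOH, K2CO3, CH2Cl2, 25 °C
Reagents that add atoms: tert-butyl hydroperoxide, CC(C)(C)OO
Why: Allylic C–H oxidation of the electron-rich trisubstituted alkene at C1, its only allylic methylene (the transformation that converts pinene-type alkenes into verbenone-type enones); the electron-poor angelate alkene should not react.

**Compound list**
1 | 3-bromo-3-methylbutan-2-one | CC(=O)C(C)(C)Br | starting material
2 | 3-methylbut-2-enal | CC(C)=CC=O | starting material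
3 | bromozinc 3,3,6-trimethyl-2-oxohept-5-en-4-olate (racemic) | CC(=O)C(C)(C)C(O[Zn]Br)C=C(C)C | intermediate
4 | methyl 3,3,6-trimethyl-2-oxohept-5-en-4-yl carbonate (racemic) | CC(=O)C(C)(C)C(OC(=O)OC)C=C(C)C | intermediate
5 | (4E)-3,3,6-trimethylhepta-4,6-dien-2-one | CC(=O)C(C)(C)/C=C/C(C)=C | intermediate
6 | but-3-en-2-one | C=CC(C)=O | starting material
7 | 3-[(1S,6R)-6-acetyl-3-methylcyclohex-2-en-1-yl]-3-methylbutan-2-one (side chains cis) | CC(=O)[C@@H]1CCC(C)=C[C@@H]1C(C)(C)C(C)=O | intermediate
8 | 3-methyl-3-[(1S,6R)-3-methyl-6-(prop-1-en-2-yl)cyclohex-2-en-1-yl]butan-2-one | C=C(C)[C@@H]1CCC(C)=C[C@@H]1C(C)(C)C(C)=O | intermediate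
9 | B-alkyl-9-borabicyclo[3.3.1]nonane from 8 (boron on the terminal carbon of the former isopropenyl group; side-chain epimers) | CC(CB1C2CCCC1CCC2)[C@@H]1CCC(C)=C[C@@H]1C(C)(C)C(C)=O | intermediate
10 | 3-[(1R,6R)-6-(1-hydroxypropan-2-yl)-3-methylcyclohex-2-en-1-yl]-3-methylbutan-2-one (side-chain epimers) | OCC(C)[C@@H]1CCC(C)=C[C@@H]1C(C)(C)C(C)=O | intermediate
11 | 2-[(1R,2R)-4-methyl-2-(2-methyl-3-oxobutan-2-yl)cyclohex-3-en-1-yl]propanal (side-chain epimers) | O=CC(C)[C@@H]1CCC(C)=C[C@@H]1C(C)(C)C(C)=O | intermediate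
12 | 2-[(1R,2R)-4-methyl-2-(2-methyl-3-oxobutan-2-yl)cyclohex-3-en-1-yl]propanenitrile (side-chain epimers) | N#CC(C)[C@@H]1CCC(C)=C[C@@H]1C(C)(C)C(C)=O | intermediate
13 | 2-[(1R,4S,5S,6S)-1-methyl-5-(2-methyl-3-oxobutan-2-yl)-7-oxabicyclo[4.1.0]heptan-4-yl]propanenitrile (side-chain epimers) | N#CC(C)[C@@H]1CC[C@@]2(C)O[C@H]2[C@@H]1C(C)(C)C(C)=O | intermediate
14 | 2-[(1R,4S,5S,6S)-1-methyl-5-{2-methyl-3-[(trimethylsilyl)oxy]but-3-en-2-yl}-7-oxabicyclo[4.1.0]heptan-4-yl]propanenitrile (side-chain epimers) | N#CC(C)[C@@H]1CC[C@@]2(C)O[C@H]2[C@@H]1C(C)(C)C(=C)O[Si](C)(C)C | intermediate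
15 | potassium 6-cyano-2,6-dimethyl-7-{2-methyl-3-[(trimethylsilyl)oxy]but-3-en-2-yl}bicyclo[3.1.1]heptan-2-olate (ring configuration as in 18) | N#C[C@@]1(C)[C@@H]2CC[C@@](C)([O-])[C@H]1[C@@H]2C(C)(C)C(=C)O[Si](C)(C)C.[K+] | intermediate
16 | potassium 3-{6-cyano-2,6-dimethyl-2-[(trimethylsilyl)oxy]bicyclo[3.1.1]heptan-7-yl}-3-methylbut-1-en-2-olate (ring configuration as in 18) | N#C[C@@]1(C)[C@@H]2CC[C@@](C)(O[Si](C)(C)C)[C@H]1[C@@H]2C(C)(C)C(=C)[O-].[K+] | intermediate
17 | 9-amino-3-[(trimethylsilyl)oxy]longipin-8-en-7-one (configuration as in 18) | O=C1C=C(N)[C@@]2(C)[C@@H]3CC[C@@](C)(O[Si](C)(C)C)[C@H]2[C@@H]3C1(C)C | intermediate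
18 | (3R,4S,5R,10S,11R)-3-hydroxylongipinane-7,9-dione | O=C1CC(=O)[C@@]2(C)[C@@H]3CC[C@@](C)(O)[C@H]2[C@@H]3C1(C)C | intermediate
19 | (3R,4S,5R,9R,10S,11R)-3,9-dihydroxylongipinan-7-one | O=C1C[C@@H](O)[C@@]2(C)[C@@H]3CC[C@@](C)(O)[C@H]2[C@@H]3C1(C)C | intermediate
20 | (3R,4S,5R,7R,9R,10S,11R)-3,7-dihydroxylongipinan-9-yl acetate | O[C@@H]1C[C@@H](OC(C)=O)[C@@]2(C)[C@@H]3CC[C@@](C)(O)[C@H]2[C@@H]3C1(C)C | intermediate
21 | angelic acid, (2Z)-2-methylbut-2-enoic acid | C/C=C(/C)C(=O)O | starting material
22 | (2Z)-2-methylbut-2-enoic 2,4,6-trichlorobenzoic anhydride | C/C=C(/C)C(=O)OC(=O)c1c(Cl)cc(Cl)cc1Cl | intermediate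
23 | (3R,4S,5R,7R,9R,10S,11R)-9-acetoxy-3-hydroxylongipinan-7-yl (2Z)-2-methylbut-2-enoate | C/C=C(/C)C(=O)O[C@@H]1C[C@@H](OC(C)=O)[C@@]2(C)[C@@H]3CC[C@@](C)(O)[C@H]2[C@@H]3C1(C)C | intermediate
24 | (4R,5R,7R,9R,10S,11R)-9-acetoxylongipin-2-en-7-yl (2Z)-2-methylbut-2-enoate | C/C=C(/C)C(=O)O[C@@H]1C[C@@H](OC(C)=O)[C@@]2(C)[C@@H]3CC=C(C)[C@H]2[C@@H]3C1(C)C | intermediate
25 | (4R,5S,7R,9R,10R,11R)-9-acetoxy-1-oxolongipin-2-en-7-yl (2Z)-2-methylbut-2-enoate (CNP0260482.1) | C/C=C(/C)C(=O)O[C@@H]1C[C@@H](OC(C)=O)[C@@]2(C)[C@@H]3C(=O)C=C(C)[C@H]2[C@@H]3C1(C)C | target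

**Totals**
Total step count: 14. Longest linear sequence: 14 steps (from 1 and 2).

**Steps most likely to fail**

Step 9. The relay may break down in two ways: the silyl mask may be lost before the cyclobutane has closed, so that the C8 enolate opens the epoxide in a 5-exo mode, or the enolate may fail to add to the hindered nitrile. The fallback separates the two bond formations and makes C8–C9 by an aldol reaction. It sets out from 14: LiN(i-Pr)2 in THF, followed by Me3SiCl, should give only the epoxynitrile cyclisation product, the bis-silyl cyclobutane nitrile F1. i-Bu2AlH at −78 °C with a buffered work-up should reduce the nitrile to the aldehyde F2. Bu4NF should then unmask the enolate and close the seven-membered ring by intramolecular aldol addition to the β-hydroxy ketone F3 (both C9 epimers, both hydroxyls free). Dess–Martin oxidation of the secondary alcohol returns to 18.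

Step 10. The reagent may discriminate poorly between the two carbonyl groups, reducing C7 first or both. The fallback sets out from 18: exhaustive CBS reduction with the same (S)-catalyst and excess BH3·SMe2 should give the 7R,9R-configured triol F4, since both carbonyls present the same large/small pattern to the catalyst. Acetylation of the less shielded C9 hydroxyl (Ac2O, 2,4,6-collidine, −20 °C) then returns to 20, replacing regioselective reduction by regioselective acylation.

Step 13. Elimination may run towards the C3 methyl group, or ionisation at C3 may trigger opening or a Wagner–Meerwein shift of the cyclobutane. The fallback sets out from 23 and builds the alkene from a ketone instead. POCl3 in pyridine (anti elimination, possible only with the methyl hydrogens) should give the exocyclic alkene F5. Ozonolysis of this electron-rich alkene (Me2S work-up) gives the C3 ketone F6. Tf2O with 2,6-di-tert-butylpyridine gives the enol triflate F7, enolisation being possible only towards C2 because C4 is a bridgehead. Negishi coupling with MeZnCl and Pd(PPh3)4 returns to 24.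

**Further compounds**
F1 | step 9 | 2,6-dimethyl-7-{2-methyl-3-[(trimethylsilyl)oxy]but-3-en-2-yl}-2-[(trimethylsilyl)oxy]bicyclo[3.1.1]heptane-6-carbonitrile (configuration as in 18) | N#C[C@@]1(C)[C@@H]2CC[C@@](C)(O[Si](C)(C)C)[C@H]1[C@@H]2C(C)(C)C(=C)O[Si](C)(C)C
F2 | step 9 | 2,6-dimethyl-7-{2-methyl-3-[(trimethylsilyl)oxy]but-3-en-2-yl}-2-[(trimethylsilyl)oxy]bicyclo[3.1.1]heptane-6-carbaldehyde (configuration as in 18) | O=C[C@@]1(C)[C@@H]2CC[C@@](C)(O[Si](C)(C)C)[C@H]1[C@@H]2C(C)(C)C(=C)O[Si](C)(C)C
F3 | step 9 | 3,9-dihydroxylongipinan-7-one, both C9 epimers (other centres as in 18) | O=C1CC(O)[C@@]2(C)[C@@H]3CC[C@@](C)(O)[C@H]2[C@@H]3C1(C)C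
F4 | step 10 | (3R,4S,5R,7R,9R,10S,11R)-longipinane-3,7,9-triol | O[C@@H]1C[C@@H](O)[C@@]2(C)[C@@H]3CC[C@@](C)(O)[C@H]2[C@@H]3C1(C)C
F5 | step 13 | 9-acetoxy-3-methylidene-15-norlongipinan-7-yl (2Z)-2-methylbut-2-enoate (exocyclic C3=CH2 isomer of 24) | C/C=C(/C)C(=O)O[C@@H]1C[C@@H](OC(C)=O)[C@@]2(C)[C@@H]3CCC(=C)[C@H]2[C@@H]3C1(C)C
F6 | step 13 | 9-acetoxy-3-oxo-3-demethyllongipinan-7-yl (2Z)-2-methylbut-2-enoate (C3 ketone) | C/C=C(/C)C(=O)O[C@@H]1C[C@@H](OC(C)=O)[C@@]2(C)[C@@H]3CCC(=O)[C@H]2[C@@H]3C1(C)C
F7 | step 13 | 9-acetoxy-3-demethyl-3-{[(trifluoromethyl)sulfonyl]oxy}longipin-2-en-7-yl (2Z)-2-methylbut-2-enoate (enol triflate) | C/C=C(/C)C(=O)O[C@@H]1C[C@@H](OC(C)=O)[C@@]2(C)[C@@H]3CC=C(OS(=O)(=O)C(F)(F)F)[C@H]2[C@@H]3C1(C)C
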